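The rate constants are assumed; the run is a simulation.

Each living end costs one initiator, so c(living end) cannot pass 6.5 µM. You can build a ceiling on that impossibility.

in all of them: transfer agent 0.0150 mM; initiator 6.5 µM
- west: free monomer 0.50 mM (fed, over 4.80 s); time 6.0 s; all but free monomer at the start; free monomer goes in evenly over 4.80 s, the run ends at 6.0 s
- north-east: free monomer 0.50 mM; one stirred flow tank at steady state, fed with the mixture as stated, mean residence time 6.0 s
- south-west: free monomer 0.50 mM; time 6.0 s; everything together in a closed stirred flask, run for 6.0 s

    free monomer + initiator → living end + monomer in chains (k1 = 3900 M⁻¹ s⁻¹)
    free monomer + living end → monomer in chains + living end, rate k2*[living end]*[free monomer] (k2 = 1.3 × 10⁵ M⁻¹ s⁻¹)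
    living end + transfer agent → dead chain (k3 = 24000 M⁻¹ s⁻¹)
    free monomer → uncatalysed product (k4 = 0.52 s⁻¹)

1. the set-up with the highest share of monomer in chains in all that became monomer in chains or uncatalysed product, at the outlet or at the end ("none" if the first two lie within 2 percentage points) (west / north-east / south-west / none)
2. share of monomer in chains in all that became monomer in chains or uncatalysed product, at the outlet or at the end, west
3. share of monomer in chains in all that became monomer in chains or uncatalysed product, at the outlet or at the end, north-east
4. share of monomer in chains in all that became monomer in chains or uncatalysed product, at the outlet or at the end, south-west

Free monomer has two exits. Chains take it at k2·c(living end), the uncatalysed step at k4. Set these equal and you get the break-even level of living ends, c* = k4/k2 = 0.00400 mM. The share in chains is then c(living end)/(c(living end) + c*), a selectivity factor in another form. Step 1 takes one free monomer per initiator, so it can put at most 1.30 % of the charged free monomer into chains.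

With c(living end) at the full charge, the share reaches 61.9 % in west, north-east and south-west alike.

Now tighten this by hand for south-west. Free monomer lasts between 0.733 s and 1.92 s, and transfer gives a living end a lifetime of 2.78 s. The short life, counting losses by transfer, gives 55.5 %. The long life, with the initiator caught during the short one, gives 38.2 %. These are estimates, not proofs.

In north-east, take every initiator as caught and hold the transfer agent at its charge. Then c(living end) is about 0.00206 mM, so I put the share near 34.0 %, less than my low south-west estimate. For west I commit to the ceiling.

The forecast gives 42 % for south-west, 38 % for west and 31 % for north-east, so south-west is best, holding that “the flow tank holds living ends lowest”. Its south-west value lies inside my range, and its west value lies below my ceiling.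

| set-up | by hand | forecast | simulation |
|---|---|---|---|
| south-west | 38.2 % to 55.5 % | 42 % | 42.2 % |
| north-east | near 34.0 % | 31 % | 29.5 % |
| west | below 61.9 % | 38 % | 36.2 % |

The best set-up is south-west. Even there, less ends in chains than as uncatalysed product, 41.9 % against 57.5 %. In west at 3.20 s, free monomer goes the uncatalysed way 1.5 times as fast as into chains, and c(living end), read as 0.00263 mM at 3.00 s, stands below c*.

Read through c*, west's share means an effective level equal to 35.0 % of its initiator charge. Keep that fraction in the neighbour charged with 0.026 mM of initiator: the level is 0.00910 mM, above c*, and the share is 69.5 %. The computed share is 65.9 %, with monomer in chains holding most.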